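Slowness is the thing to reckon with here: by 12 d the flask will show how far a slow loss of target has run, and the teal run is the evidence you have for that loss.

| flask | substrate | remark | time |
|---|---|---|---|
| teal | 0.065 M | run made earlier |  |
| flask | 0.13 M |  | 12 d |

- teal (time / d: isomer of the product A / %, target / %, substrate / %): 0.208: 9.3, 55.6, 22.3; 0.417: 6.1, 57.3, 18.8; 1.04: 5.6, 48.3, 18.5; 2.50: 6.4, 36.6, 18.8

(readings scatter by 1 percentage point)

1. share of isomer of the product A in isomer of the product A plus target at 10 min
2. share of isomer of the product A in isomer of the product A plus target at 6.0 h
3. share of isomer of the product A in isomer of the product A plus target at 12 d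
4. which of isomer of the product A and target there is more of at 12 d

- the earlier runs were read with a standard deviation of 1 percentage point
- a reading or a percentage of target counts all its forms, free or not

From 0.417 d to 2.50 d the teal run's substrate reads 18.8% and then 18.8%, while target falls from 57.3% to 36.6%, a far larger change. A plain first-order equilibrium would take substrate down with target, so my own reckoning takes most target to be undissolved, holding the solution and its substrate at a constant concentration, 12.2 mM as read in teal, and not at a constant percentage. Whatever leaves that solution then leaves at a steady rate, a zero-order loss. Between 1.04 d and 2.50 d teal gives 5.21 mM d⁻¹ for D, the drain, meaning the target lost per litre per day while undissolved target stands.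

If the solution and what has left it match teal per litre, the flask's extra charge all sits in target, which gives 88.8 mM at 2.50 d. At D that stock lasts 17.0 d, longer than the 9.50 d remaining, so 39.3 mM of target should stand at 12 d, against 4.16 mM of isomer of the product A as read in teal. My share is therefore 9.57%, with target ahead.

The forecast gives 20% at 10 min and 12% at 6.0 h, and at 12 d it differs from my reckoning, with 55% and isomer of the product A ahead (“Isomer narrowly leads”).

The flask gives 9.40%, 8.92% and 7.73%, and target leads, 39.1% against 3.28%.

    substrate ⇌ isomer of the product B (K = 15.0, k = 0.0150 h⁻¹)
    substrate ⇌ target (K = 0.120, k = 0.870 h⁻¹)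
    crystals ⇌ target, rate k3*(cs3 - [target]) while solid is left; crystals form when [target] > cs3 (solubility = 1.50 mM, k = 7.30 h⁻¹)
    substrate ⇌ dormant form (K = 1.20, k = 0.0460 h⁻¹)
    substrate ⇌ isomer of the product A (K = 0.350, k = 0.0600 h⁻¹)

By 1.20 d the flask's substrate had gone mostly to target, with crystals at 69.5% and substrate down to 9.29%. From then to 12 d, with crystals down to 38.0% and substrate at 9.38%, isomer of the product B rose from 6.44% to 37.0% while isomer of the product A went from 3.36% to 3.28%. Over those days the flask's drain was 3.79 mM d⁻¹, slower than D, and the flask's target at 12 d stood at 50.9 mM, above my 39.3 mM.

Now take a neighbour flask charged with 0.052 M: the same reckoning gives 10.8 mM of target at 2.50 d, which D clears in 2.07 d, well inside the 9.50 d remaining. Computed, that neighbour flask ends with crystals at 0%, target at 1.33% and isomer of the product A ahead at 3.94%, a share of 74.8%.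

The readings were computed with made-up constants, and the scatter is random.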